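The cyclohexene ring is numbered C1 (methyl-bearing), C2 (=CH), C3 (pyranone-bearing), C4 (isopropyl-bearing), C5 and C6, and the route rests on cutting C1–C2 and C5–C6. C1 and C6 then form a propyne unit, and C2–C3–C4–C5, which holds both stereocentres, becomes a cyclobutanone with C2 as carbonyl carbon. The key step exploits the strain of that four-membered ring: zerovalent nickel inserts 1-(trimethylsilyl)propyne into the unsubstituted C2–C5 bond, building the six-membered ring and a 2-methyl enone in one operation while C3 and C4 stay untouched. The precursor is the enantiopure trans-2,3-disubstituted cyclobutanone whose tert-butyl acetate arm on C3 later becomes the pyranone.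

Key step: step 6

Remark on labels: C1–C6 in the Why lines are the ring atoms as numbered in the first paragraph; locants inside compound names follow nomenclature rules.

Assumption: the lithium azaenolate of a cyclobutanone SAMP hydrazone is taken to be alkylated on the same face as that of the cyclohexanone analogue (new α-centre R); if the sense proved opposite, the enantiomeric auxiliary RAMP would be used in steps 3 and 4.

Step 1
Reactants: 1 3-methylbut-1-ene; 2 trichloroacetyl chloride
Product: 4 2,2-dichloro-3-(propan-2-yl)cyclobutan-1-one (racemic), via dichloroketene 3 (not isolated)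
Conditions: Zn–Cu couple, Et2O/DME, 10 → 35 °C, excess 1
Reagents that add atoms: none
Why: Ketene–alkene [2+2] cycloaddition in which dichloroketene, released from 2 by zinc, adds to the terminal alkene with its carbonyl carbon at the CH2 terminus, so that CCl2 sits next to the isopropyl-bearing carbon; the one stereocentre forms racemic and ceases to be a stereocentre in step 2.

Step 2
Reactants: 4
Product: 5 3-(propan-2-yl)cyclobutan-1-one
Conditions: Zn dust, AcOH, 25 → 60 °C
Reagents that add atoms: none
Why: Reductive dechlorination of an α,α-dichloroketone by zinc in acetic acid, which removes both chlorines without opening the ring and leaves an achiral ketone whose two α-CH2 groups are enantiotopic; no stereocentre is formed.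

Step 3
Reactants: 5
Product: 6 (2S)-2-(methoxymethyl)-N-[3-(propan-2-yl)cyclobutylidene]pyrrolidin-1-amine (both C=N isomers)
Conditions: SAMP, neat, 60 °C
Reagents that add atoms: SAMP, (S)-1-amino-2-(methoxymethyl)pyrrolidine, COC[C@@H]1CCCN1N
Why: Hydrazone formation between the ketone and the chiral hydrazine, driven by loss of water; no stereocentre is formed and both C=N isomers are carried on.

Step 4
Reactants: 6; 7 tert-butyl bromoacetate
Product: 8 tert-butyl 2-[(1R,2R)-4-{[(2S)-2-(methoxymethyl)pyrrolidin-1-yl]imino}-2-(propan-2-yl)cyclobutyl]acetate
Conditions: LiN(iPr)2, THF, 0 °C; then 7 (about 0.5 equiv), −100 → −78 °C; aq. NH4Cl; chromatography, recovered 6 recycled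
Reagents that add atoms: none
Why: SAMP-hydrazone α-alkylation in which the auxiliary directs the bromoacetate to one face of the lithium azaenolate and so fixes the arm-bearing carbon C3 as R, while the auxiliary cannot choose between the two enantiotopic α-CH2 groups in the deprotonation, so that only the regioisomeric azaenolate whose auxiliary-favoured face is also anti to the isopropyl group should be alkylated fast and, with the electrophile limiting, the trans hydrazone (C4 thereby R) should dominate, the minor cis isomer being removed by chromatography and unreacted azaenolate returning 6.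

Step 5
Reactants: 8
Product: 9 tert-butyl 2-[(1R,2R)-4-oxo-2-(propan-2-yl)cyclobutyl]acetate
Conditions: saturated aq. oxalic acid, Et2O, 20 °C, two-phase
Reagents that add atoms: water, O
Why: Mild two-phase acid hydrolysis of the hydrazone, a method that frees α-substituted ketones without epimerisation and returns the auxiliary; the tert-butyl ester is stable and no stereocentre is touched.

Step 6
Reactants: 9; 10 1-(trimethylsilyl)propyne
Product: 11 tert-butyl 2-[(1R,6R)-3-methyl-2-oxo-6-(propan-2-yl)-4-(trimethylsilyl)cyclohex-3-en-1-yl]acetate
Conditions: Ni(cod)2 (10 mol %), PCy3 (20 mol %), toluene, 100 °C, sealed tube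
Reagents that add atoms: none
Why: The C2 carbonyl and the alkyne couple oxidatively on zerovalent nickel to an oxanickelacyclopentene in which C2 is bonded to the methyl-bearing alkyne carbon (C1) and nickel holds the silyl-bearing carbon (C6); β-carbon elimination then breaks the strained C2–C5 bond to give a seven-membered nickelacycle, and C(sp3)–C(sp2) reductive elimination joins C5 to C6. The closest known reaction type is the nickel-catalysed intermolecular insertion of internal alkynes into cyclobutanones to give cyclohex-2-enones, a formal [4+2] driven by release of ring strain. The six-membered ring is therefore closed by two-carbon ring expansion, its last bond C5–C6 coming from reductive elimination out of the nickelacycle and not from cyclisation of an open chain. No stereocentre is created: C3 and C4 are carried over from 9, and C3, being α to the ketone before and after, can only relax toward the trans (diequatorial) arrangement that the target needs. The step needs site selectivity for the C2–C5 bond over C2–C3, which should follow from β-carbon elimination giving a primary alkylnickel at C5 instead of a crowded secondary one at C3 (flanked by the arm and the isopropyl-bearing C4), helped by the bulky, weakly coordinating tert-butyl ester. It also needs one alkyne orientation, which the silyl group should secure by taking the nickel-bound position in the oxidative coupling, as silylalkynes do in nickel-mediated couplings with carbonyl compounds, so that methyl ends up at C1 next to the carbonyl.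

Step 7
Reactants: 11
Product: 12 tert-butyl 2-[(1R,6R)-3-methyl-2-oxo-6-(propan-2-yl)cyclohex-3-en-1-yl]acetate
Conditions: Bu4NF·3H2O, THF, 0 → 25 °C
Reagents that add atoms: none
Why: Fluoride-induced protodesilylation of an alkenylsilane, eased because C6 is the β-carbon of the enone (a vinylogous acylsilane), with water protonating C6 so that the C1=C6 double bond stays in place; no stereocentre is formed and C3 can only equilibrate toward the wanted trans isomer.

Step 8
Reactants: 12
Product: 13 tert-butyl 2-[(1R,6R)-3-methyl-2-[2-(4-methylbenzenesulfonyl)hydrazinylidene]-6-(propan-2-yl)cyclohex-3-en-1-yl]acetate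
Conditions: TsNHNH2, EtOH, 40 °C
Reagents that add atoms: 4-methylbenzenesulfonohydrazide (TsNHNH2), Cc1ccc(cc1)S(=O)(=O)NN
Why: Tosylhydrazone formation at the enone carbonyl under neutral conditions, chosen so that the α-stereocentre C3 is not enolised; no stereocentre is formed.

Step 9
Reactants: 13
Product: 15 tert-butyl 2-[(1R,6R)-3-methyl-6-(propan-2-yl)cyclohex-2-en-1-yl]acetate, via allylic diazene 14 (not isolated)
Conditions: catecholborane, CHCl3, 0 °C; then NaOAc·3H2O, 60 °C
Reagents that add atoms: none
Why: Reductive 1,3-transposition of an α,β-unsaturated tosylhydrazone, in which catecholborane delivers hydride to C2, acetate triggers loss of sulfinate and the allylic diazene expels N2 in a retro-ene step that places hydrogen on C6 and the double bond at C1=C2; C2 ends sp2, so no stereocentre results and C3 and C4 are untouched.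

Step 10
Reactants: 15; 16 N-methoxy-N-methylacetamide
Product: 17 tert-butyl 2-[(1R,6R)-3-methyl-6-(propan-2-yl)cyclohex-2-en-1-yl]-3-oxobutanoate (both epimers at the butanoate C2)
Conditions: LiN(iPr)2, THF, −78 °C; then 16, −78 → 0 °C; AcOH
Reagents that add atoms: none
Why: Crossed Claisen-type C-acylation of the lithium ester enolate by an N-methoxy-N-methylamide, whose stable tetrahedral adduct prevents over-reaction; the new α-stereocentre forms without control and is erased when this carbon becomes pyranone C3.

Step 11
Reactants: 17; 18 (2E)-N-methoxy-N-methyl-3-phenylprop-2-enamide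
Product: 19 tert-butyl (6E)-2-[(1R,6R)-3-methyl-6-(propan-2-yl)cyclohex-2-en-1-yl]-3,5-dioxo-7-phenylhept-6-enoate (keto–enol mixture)
Conditions: LiN(iPr)2 (2.2 equiv), THF, −78 → 0 °C; then 18, −78 → 0 °C; AcOH
Reagents that add atoms: none
Why: γ-Acylation of the β-keto ester dianion (deprotonated at the α-CH and then at the terminal methyl) by the N-methoxy-N-methylamide of cinnamic acid, the hard terminal carbanion attacking the amide carbonyl and not the β-carbon; no new stereocentre is formed and the E-alkene is retained.

Step 12
Reactants: 19
Product: 21 4-hydroxy-3-[(1R,6R)-3-methyl-6-(propan-2-yl)cyclohex-2-en-1-yl]-6-[(E)-2-phenylethenyl]-2H-pyran-2-one, via acylketene 20 (not isolated)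
Conditions: toluene, 110 °C
Reagents that add atoms: none
Why: Thermal loss of tert-butanol from the β-keto tert-butyl ester gives an acylketene that is trapped by the enol oxygen of the 5-keto group (lactonisation by 6π-electrocyclisation) and tautomerises to the 4-hydroxy-2-pyranone under neutral conditions that spare the ring alkene; no stereocentre is formed.

Compound list
1 | 3-methylbut-1-ene | CC(C)C=C | starting material
2 | trichloroacetyl chloride | ClC(Cl)(Cl)C(Cl)=O | starting material
3 | dichloroketene | ClC(Cl)=C=O | intermediate
4 | 2,2-dichloro-3-(propan-2-yl)cyclobutan-1-one (racemic) | CC(C)C1CC(=O)C1(Cl)Cl | intermediate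
5 | 3-(propan-2-yl)cyclobutan-1-one | CC(C)C1CC(=O)C1 | intermediate
6 | (2S)-2-(methoxymethyl)-N-[3-(propan-2-yl)cyclobutylidene]pyrrolidin-1-amine (both C=N isomers) | COC[C@@H]1CCCN1N=C1CC(C(C)C)C1 | intermediate
7 | tert-butyl bromoacetate | CC(C)(C)OC(=O)CBr | starting material
8 | tert-butyl 2-[(1R,2R)-4-{[(2S)-2-(methoxymethyl)pyrrolidin-1-yl]imino}-2-(propan-2-yl)cyclobutyl]acetate (trans) | C1[C@H](C(C)C)[C@@H](CC(=O)OC(C)(C)C)C1=NN1CCC[C@H]1COC | intermediate
9 | tert-butyl 2-[(1R,2R)-4-oxo-2-(propan-2-yl)cyclobutyl]acetate (trans) | C1[C@H](C(C)C)[C@@H](CC(=O)OC(C)(C)C)C1=O | intermediate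
10 | 1-(trimethylsilyl)propyne | CC#C[Si](C)(C)C | starting material
11 | tert-butyl 2-[(1R,6R)-3-methyl-2-oxo-6-(propan-2-yl)-4-(trimethylsilyl)cyclohex-3-en-1-yl]acetate (trans) | CC1=C([Si](C)(C)C)C[C@H](C(C)C)[C@@H](CC(=O)OC(C)(C)C)C1=O | intermediate
12 | tert-butyl 2-[(1R,6R)-3-methyl-2-oxo-6-(propan-2-yl)cyclohex-3-en-1-yl]acetate (trans) | CC1=CC[C@H](C(C)C)[C@@H](CC(=O)OC(C)(C)C)C1=O | intermediate
13 | tert-butyl 2-[(1R,6R)-3-methyl-2-[2-(4-methylbenzenesulfonyl)hydrazinylidene]-6-(propan-2-yl)cyclohex-3-en-1-yl]acetate | CC1=CC[C@H](C(C)C)[C@@H](CC(=O)OC(C)(C)C)C1=NNS(=O)(=O)c1ccc(C)cc1 | intermediate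
14 | tert-butyl 2-[(1R,6R)-2-diazenyl-3-methyl-6-(propan-2-yl)cyclohex-3-en-1-yl]acetate (both epimers at the diazenyl carbon) | CC1=CC[C@H](C(C)C)[C@@H](CC(=O)OC(C)(C)C)C1N=N | intermediate
15 | tert-butyl 2-[(1R,6R)-3-methyl-6-(propan-2-yl)cyclohex-2-en-1-yl]acetate (trans) | CC1=C[C@H](CC(=O)OC(C)(C)C)[C@@H](C(C)C)CC1 | intermediate
16 | N-methoxy-N-methylacetamide | CC(=O)N(C)OC | starting material
17 | tert-butyl 2-[(1R,6R)-3-methyl-6-(propan-2-yl)cyclohex-2-en-1-yl]-3-oxobutanoate (both epimers at the butanoate C2) | CC1=C[C@H](C(C(C)=O)C(=O)OC(C)(C)C)[C@@H](C(C)C)CC1 | intermediate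
18 | (2E)-N-methoxy-N-methyl-3-phenylprop-2-enamide | CON(C)C(=O)/C=C/c1ccccc1 | starting material
19 | tert-butyl (6E)-2-[(1R,6R)-3-methyl-6-(propan-2-yl)cyclohex-2-en-1-yl]-3,5-dioxo-7-phenylhept-6-enoate | CC1=C[C@H](C(C(=O)CC(=O)/C=C/c2ccccc2)C(=O)OC(C)(C)C)[C@@H](C(C)C)CC1 | intermediate
20 | (6E)-2-[(1R,6R)-3-methyl-6-(propan-2-yl)cyclohex-2-en-1-yl]-7-phenylhepta-1,6-diene-1,3,5-trione (acylketene) | CC1=C[C@H](C(=C=O)C(=O)CC(=O)/C=C/c2ccccc2)[C@@H](C(C)C)CC1 | intermediate
21 | 4-hydroxy-3-[(1R,6R)-3-methyl-6-(propan-2-yl)cyclohex-2-en-1-yl]-6-[(E)-2-phenylethenyl]-2H-pyran-2-one | CC1=C[C@H](c2c(O)cc(/C=C/c3ccccc3)oc2=O)[C@@H](C(C)C)CC1 | target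

Total step count: 12 steps.
Longest linear sequence: 12 steps (1 and 2 to 21).

Steps most likely to fail

Step 6. What may go wrong: β-carbon elimination on the substituted side (C2–C3) instead of C2–C5, insertion of the alkyne in the reverse orientation, or alkyne oligomerisation outrunning insertion. Fallback: the enone is taken from the chiral pool instead of being made by ring expansion. Purchased (S)-carvone is hydrogenated at the isopropenyl group only (H2, RhCl(PPh3)3, benzene) to (5S)-2-methyl-5-(propan-2-yl)cyclohex-2-en-1-one F1. Its kinetic cross-conjugated lithium enolate (LiN(iPr)2, THF, −78 °C) is then alkylated with tert-butyl bromoacetate anti to the neighbouring isopropyl group. This fallback sets out from 7 (together with the purchased terpene) and comes back to the route at 12, after which steps 8 to 12 are unchanged.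

Step 4. What may go wrong: deprotonation of both enantiotopic α-CH2 groups with too little rate difference between the matched and mismatched azaenolates. This would cost material and diastereomeric purity, and later α-epimerisation would turn that into loss of enantiomeric purity. Fallback: the two α-positions of the ketone are told apart at the enolisation stage instead of at the alkylation stage. Ketone 5 is deprotonated with a homochiral lithium amide, lithium bis[(1R)-1-phenylethyl]amide or its antipode (whichever gives the R series), in THF at −100 °C with Me3SiCl present, to give trimethyl{[(3R)-3-(propan-2-yl)cyclobut-1-en-1-yl]oxy}silane F2. F2 is then alkylated regiospecifically with 7 under visible-light photoredox catalysis (Ir(ppy)3, MeCN, blue light), the ester-substituted radical adding anti to the isopropyl group and the silyl group being lost. This fallback sets out from 5 and comes back at 9.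

Step 7. What may go wrong: cleavage of the C–Si bond by fluoride is too slow, so that base-induced self-condensation of the enone takes over. Fallback: a silyl group built for fluoride cleavage is used in the ring expansion. Benzyl(dimethyl)(prop-1-yn-1-yl)silane F3 (from prop-1-ynylmagnesium bromide and benzylchlorodimethylsilane) replaces 10 in the nickel-catalysed insertion with 9. This gives tert-butyl 2-[(1R,6R)-4-[benzyl(dimethyl)silyl]-3-methyl-2-oxo-6-(propan-2-yl)cyclohex-3-en-1-yl]acetate F4. Bu4NF in THF at 0 °C first cleaves the Si–benzyl bond, and the resulting fluorosilane is protodesilylated readily. This fallback sets out from 9 and comes back at 12.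

Further compounds
F1 | step 6 | (5S)-2-methyl-5-(propan-2-yl)cyclohex-2-en-1-one | CC1=CC[C@H](C(C)C)CC1=O
F2 | step 4 | trimethyl{[(3R)-3-(propan-2-yl)cyclobut-1-en-1-yl]oxy}silane | C1[C@H](C(C)C)C=C1O[Si](C)(C)C
F3 | step 7 | benzyl(dimethyl)(prop-1-yn-1-yl)silane | CC#C[Si](C)(C)Cc1ccccc1
F4 | step 7 | tert-butyl 2-[(1R,6R)-4-[benzyl(dimethyl)silyl]-3-methyl-2-oxo-6-(propan-2-yl)cyclohex-3-en-1-yl]acetate | CC1=C([Si](C)(C)Cc2ccccc2)C[C@H](C(C)C)[C@@H](CC(=O)OC(C)(C)C)C1=O
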